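**Strategy**

The cyclopentane ring of the hydrindane is cut at the two bonds that join an acetone-type three-carbon unit (ring-fusion CH, carbinol carbon, its CH2) to an isoprene unit (the second CH2, the other ring-fusion CH and, outside this ring, the hydroperoxide-bearing carbon with its CH2 and CH3). One flask joins both: the dianion of dimethyl (2-oxopropyl)phosphonate displaces one bromide of (E)-1,4-dibromo-2-methylbut-2-ene, and a chiral zerovalent palladium catalyst closes the ring through the π-allyl complex to a 2-phosphono-3-isopropenylcyclopentanone. Methylenation, arylation, methyl addition and prenylation follow; a biomimetic aerobic radical cyclization finally closes the spiro ring and installs the hydroperoxide.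

Key step: step 1

Assumption (chemistry): the 2-acetylcyclohexane-1,3,5-trione part is drawn as one enol tautomer and its tautomers are treated as one compound; the ligand enantiomer that gives the (5S) centre of 4 is chosen by trial.

**Route**

Step 1
Reactants: 1 dimethyl (2-oxopropyl)phosphonate; 2 (E)-1,4-dibromo-2-methylbut-2-ene
Product: 4 dimethyl [(1S,5S)-2-oxo-5-(prop-1-en-2-yl)cyclopentyl]phosphonate, via acyclic allylic bromide 3 (not isolated)
Conditions: NaH, THF, 0 °C; n-BuLi, 0 °C; added to 2 (1.2 equiv), THF, −78 → −40 °C; then Pd2(dba)3·CHCl3 (2.5 mol %), trans-N,N′-bis[2-(diphenylphosphanyl)benzoyl]cyclohexane-1,2-diamine (7.5 mol %) of the handedness that gives the (5S) centre, −40 → 0 °C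
Reagents that add atoms: none
Why: The γ-carbanion of the 1,3-dianion of 1 displaces the more SN2-reactive, γ-substituted (prenyl-type) bromide of 2 and so forms the CH2–CH2 bond, leaving the α-phosphonyl enolate 3 with a methallyl-type bromide; zerovalent palladium ionises that bromide to a 2-methyl-π-allyl complex, which the enolate carbon attacks at the internal terminus to form the CH–CH bond and release the isopropenyl group. The closest known reaction type is the γ-alkylation of β-keto ester or β-keto phosphonate dianions with 1,4-dihalobut-2-enes followed by SN2′ or Tsuji–Trost closure to 2-acyl-3-vinylcyclopentanone derivatives. The only ring closed, the cyclopentanone, forms by 5-exo attack of carbon on the allyl terminus, preferred over 7-endo attack at the CH2 terminus and over O-allylation, which is reversible under palladium catalysis. The isopropenyl-bearing ring CH is set by the chiral ligand, because the two faces of the π-allyl complex interconvert through the unsubstituted CH2 terminus before the ring closes (dynamic kinetic control), while the phosphonate-bearing CH is epimerisable and settles trans to it. The step needs site selectivity between the two bromides, secured by the higher SN2 rate of the bromide on the CH2 attached to the CH= carbon, and it needs the uncatalysed racemic SN2′ closure to stay slow, secured by adding the catalyst at −40 °C before warming.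

Step 2
Reactants: 4 dimethyl [(1S,5S)-2-oxo-5-(prop-1-en-2-yl)cyclopentyl]phosphonate
Product: 5 (3S)-2-methylidene-3-(prop-1-en-2-yl)cyclopentan-1-one
Conditions: 37% aq. HCHO, K2CO3, THF/H2O, 0 °C; used at once
Reagents that add atoms: formaldehyde, C=O
Why: Horner–Wadsworth–Emmons olefination of the cyclic β-keto phosphonate with formaldehyde should give the exocyclic enone under conditions too mild to deprotonate the γ-CH, so the isopropenyl-bearing stereocentre is kept while the epimerisable phosphonate-bearing centre is erased.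

Step 3
Reactants: 5 (3S)-2-methylidene-3-(prop-1-en-2-yl)cyclopentan-1-one; 6 2,4,6-trihydroxyacetophenone
Product: 7 (2S,3R)-2-[(3-acetyl-2,4,6-trihydroxyphenyl)methyl]-3-(prop-1-en-2-yl)cyclopentan-1-one
Conditions: 6 (3 equiv), NaHCO3, THF/H2O, 0 → 23 °C; then Et3N (cat.), MeOH, 23 °C
Reagents that add atoms: none
Why: Michael addition of the phloroglucinol ring carbon of 6 to the exocyclic enone should form the aryl–CH2 bond irreversibly whereas O-addition is reversible, and the new α-stereocentre equilibrates through the enolate to the more stable 2,3-trans arrangement under control of the isopropenyl-bearing centre (7 may rest as a cyclic hemiketal that reopens under base).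

Step 4
Reactants: 7 (2S,3R)-2-[(3-acetyl-2,4,6-trihydroxyphenyl)methyl]-3-(prop-1-en-2-yl)cyclopentan-1-one
Product: 8 1-(2,4,6-trihydroxy-3-{[(1S,2R,5R)-2-hydroxy-2-methyl-5-(prop-1-en-2-yl)cyclopentyl]methyl}phenyl)ethan-1-one
Conditions: MeMgBr (6 equiv), CeCl3 (anhydrous), THF, −78 → 0 °C; aq. NH4Cl
Reagents that add atoms: methylmagnesium bromide, C[Mg]Br
Why: Organocerium 1,2-addition to the cyclopentanone, after the three phenols are deprotonated and the aryl ketone is thereby deactivated as a vinylogous carboxylate, should deliver methyl to the face anti to the adjacent arylmethyl group (1,2-steric control as in 2-alkylcyclopentanones), so the new hydroxyl is cis to that group.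

Step 5
Reactants: 8 1-(2,4,6-trihydroxy-3-{[(1S,2R,5R)-2-hydroxy-2-methyl-5-(prop-1-en-2-yl)cyclopentyl]methyl}phenyl)ethan-1-one; 9 1-bromo-3-methylbut-2-ene
Product: 11 2-acetyl-3,5-dihydroxy-6-{[(1S,2R,5R)-2-hydroxy-2-methyl-5-(prop-1-en-2-yl)cyclopentyl]methyl}-4,4-bis(3-methylbut-2-en-1-yl)cyclohexa-2,5-dien-1-one, via ring-monoprenylated phenol 10 (not isolated)
Conditions: 9 (2.2 equiv), NaOMe, MeOH, 0 °C; kept under argon
Reagents that add atoms: none
Why: Alkylative dearomatization of the acylphloroglucinol by C-prenylation should place the first prenyl group on the only free ring CH (10) and the second on the same, less hindered carbon rather than on the carbon carrying the branched cyclopentylmethyl group, creating the quaternary diprenyl carbon without a new stereocentre.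

Step 6
Reactants: 11 2-acetyl-3,5-dihydroxy-6-{[(1S,2R,5R)-2-hydroxy-2-methyl-5-(prop-1-en-2-yl)cyclopentyl]methyl}-4,4-bis(3-methylbut-2-en-1-yl)cyclohexa-2,5-dien-1-one
Product: 12 (1S,3′R,3a′S,7′R,7a′R)-3-acetyl-7′-hydroperoxy-3′,4-dihydroxy-3′,7′-dimethyl-5,5-bis(3-methylbut-2-en-1-yl)-1′,2′,3′,3a′,4′,6′,7′,7a′-octahydrospiro[cyclohex-3-ene-1,5′-indene]-2,6-dione
Conditions: Mn(OAc)3·2H2O (10 mol %), O2 (1 atm), AcOH, 23 °C
Reagents that add atoms: dioxygen, O=O
Why: Trivalent manganese should oxidise the ring enol to the stabilised radical at the alkylated ring carbon (oxidative free-radical cyclization under aerobic trapping), which closes 6-endo on the CH2 terminus of the isopropenyl group through a chair with the cyclopentane fused diequatorially; the tertiary radical then captures O2 on its equatorial face because the axial face is blocked by the axial carbonyl of the new spiro carbon, whose configuration rests on the expected, modest preference of the carbonyl next to the diprenyl carbon for the equatorial site.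

**Compound list**

1 | dimethyl (2-oxopropyl)phosphonate | CC(=O)CP(=O)(OC)OC | starting material
2 | (E)-1,4-dibromo-2-methylbut-2-ene | BrC/C=C(C)/CBr | starting material
3 | dimethyl [(5E)-7-bromo-6-methyl-2-oxohept-5-en-1-yl]phosphonate (formed as its enolate) | COP(=O)(OC)CC(=O)CC/C=C(C)/CBr | intermediate
4 | dimethyl [(1S,5S)-2-oxo-5-(prop-1-en-2-yl)cyclopentyl]phosphonate | COP(=O)(OC)[C@H]1[C@@H](CCC1=O)C(C)=C | intermediate
5 | (3S)-2-methylidene-3-(prop-1-en-2-yl)cyclopentan-1-one | C=C1[C@@H](CCC1=O)C(C)=C | intermediate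
6 | 2,4,6-trihydroxyacetophenone | CC(=O)c1c(O)cc(O)cc1O | starting material
7 | (2S,3R)-2-[(3-acetyl-2,4,6-trihydroxyphenyl)methyl]-3-(prop-1-en-2-yl)cyclopentan-1-one | CC(=O)c1c(O)cc(O)c(C[C@H]2[C@@H](CCC2=O)C(C)=C)c1O | intermediate
8 | 1-(2,4,6-trihydroxy-3-{[(1S,2R,5R)-2-hydroxy-2-methyl-5-(prop-1-en-2-yl)cyclopentyl]methyl}phenyl)ethan-1-one | CC(=O)c1c(O)cc(O)c(C[C@H]2[C@@H](CC[C@@]2(C)O)C(C)=C)c1O | intermediate
9 | 1-bromo-3-methylbut-2-ene (prenyl bromide) | CC(C)=CCBr | starting material
10 | 1-(2,4,6-trihydroxy-3-{[(1S,2R,5R)-2-hydroxy-2-methyl-5-(prop-1-en-2-yl)cyclopentyl]methyl}-5-(3-methylbut-2-en-1-yl)phenyl)ethan-1-one | CC(=O)c1c(O)c(CC=C(C)C)c(O)c(C[C@H]2[C@@H](CC[C@@]2(C)O)C(C)=C)c1O | intermediate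
11 | 2-acetyl-3,5-dihydroxy-6-{[(1S,2R,5R)-2-hydroxy-2-methyl-5-(prop-1-en-2-yl)cyclopentyl]methyl}-4,4-bis(3-methylbut-2-en-1-yl)cyclohexa-2,5-dien-1-one | CC(=O)C1=C(O)C(CC=C(C)C)(CC=C(C)C)C(O)=C(C[C@H]2[C@@H](CC[C@@]2(C)O)C(C)=C)C1=O | intermediate
12 | (1S,3′R,3a′S,7′R,7a′R)-3-acetyl-7′-hydroperoxy-3′,4-dihydroxy-3′,7′-dimethyl-5,5-bis(3-methylbut-2-en-1-yl)-1′,2′,3′,3a′,4′,6′,7′,7a′-octahydrospiro[cyclohex-3-ene-1,5′-indene]-2,6-dione (CNP0149131.1) | CC(=O)C1=C(O)C(CC=C(C)C)(CC=C(C)C)C(=O)[C@@]2(C[C@H]3[C@@H](CC[C@@]3(C)O)[C@](C)(OO)C2)C1=O | target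

**Step count**

Total steps: 6. Longest linear sequence: 6 (steps 1 to 6).

**Steps most likely to fail**

Step 6. The ring radical may close 5-exo on a prenyl group of the neighbouring quaternary carbon instead of 6-endo on the isopropenyl group, may be oxygenated directly at the ring carbon, and may show little discrimination between the two ring carbonyls, so that both spiro epimers form. The fallback sets out from 8 and returns at 12; it closes the spiro ring by a polar step before any prenyl group is present. The three phenols of 8 are acetylated (Ac2O, pyridine, 0 °C) to 2-acetyl-4-{[(1S,2R,5R)-2-hydroxy-2-methyl-5-(prop-1-en-2-yl)cyclopentyl]methyl}benzene-1,3,5-triyl triacetate F1. Ene-type allylic chlorination of the isopropenyl group (NaOCl, CeCl3·7H2O, CH2Cl2/H2O, 0 °C) should give the 2-(chloromethyl)allyl triacetate F2. Methanolysis of the acetates (K2CO3, MeOH) and intramolecular dearomative Tsuji–Trost C-allylation at the alkylated ring carbon (Pd2(dba)3, the chiral bisphosphine of step 1 or its mirror image) should give the prenyl-free spiro trione with an exocyclic methylene group F3. O-Allylation would need an eight-membered ring and the ligand is meant to control the spiro carbon. gem-Diprenylation of the remaining ring CH2 (9, NaOMe, MeOH) gives the diprenyl spiro trione F4. Mukaiyama–Isayama silylperoxidation (Co(acac)2, O2, Et3SiH, 1,2-dichloroethane) is expected to be selective for the 1,1-disubstituted exocyclic alkene over the trisubstituted prenyl alkenes and equatorial for the steric reason given in step 6, giving the triethylsilyl peroxide F5. Desilylation (Bu4NF, AcOH, THF) gives 12.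

Step 1. The dianion may attack the methallyl-type bromide, the enolate may close without the catalyst (loss of enantiocontrol), and O-allylation or seven-membered closure may compete. The fallback sets out from 1 and returns at 4; it uses an electrophile with one bromide only and separates the two bond formations. Commercial 2-methyl-2-vinyloxirane is opened in the SN2′ sense by bromide (LiBr, CuBr2, THF) to (2E)-4-bromo-2-methylbut-2-en-1-ol F6. This is converted (ClCO2Me, pyridine) into (2E)-4-bromo-2-methylbut-2-en-1-yl methyl carbonate F7. The dianion of 1 (NaH, then n-BuLi) displaces the bromide to give dimethyl [(5E)-7-[(methoxycarbonyl)oxy]-6-methyl-2-oxohept-5-en-1-yl]phosphonate F8. F8 is inert without catalyst; it is isolated and cyclised in a separate asymmetric Tsuji–Trost step (Pd2(dba)3, the same ligand in whichever handedness gives the (5S) centre, CH2Cl2, 0 °C) to 4.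

Step 4. Facial selectivity of the methyl addition may be poor and the basic reagent may enolise the ketone instead of adding. The fallback sets out from 7 and returns at 8. Corey–Chaykovsky methylenation under thermodynamic control (Me3S(O)I, NaH, DMSO) should place the new CH2 anti to the arylmethyl group and give 1-(2,4,6-trihydroxy-3-{[(3R,4S,5R)-5-(prop-1-en-2-yl)-1-oxaspiro[2.4]heptan-4-yl]methyl}phenyl)ethan-1-one F9. Hydride opening at the CH2 of the oxirane (LiEt3BH, THF, 0 °C) then gives 8.

Further compounds
F1 | step 6 | 2-acetyl-4-{[(1S,2R,5R)-2-hydroxy-2-methyl-5-(prop-1-en-2-yl)cyclopentyl]methyl}benzene-1,3,5-triyl triacetate | CC(=O)c1c(OC(C)=O)cc(OC(C)=O)c(C[C@H]2[C@@H](CC[C@@]2(C)O)C(C)=C)c1OC(C)=O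
F2 | step 6 | 2-acetyl-4-{[(1S,2R,5R)-5-(3-chloroprop-1-en-2-yl)-2-hydroxy-2-methylcyclopentyl]methyl}benzene-1,3,5-triyl triacetate | CC(=O)c1c(OC(C)=O)cc(OC(C)=O)c(C[C@H]2[C@@H](CC[C@@]2(C)O)C(=C)CCl)c1OC(C)=O
F3 | step 6 | (1S,3′R,3a′S,7a′R)-3-acetyl-3′,4-dihydroxy-3′-methyl-7′-methylidene-1′,2′,3′,3a′,4′,6′,7′,7a′-octahydrospiro[cyclohex-3-ene-1,5′-indene]-2,6-dione | CC(=O)C1=C(O)CC(=O)[C@@]2(C[C@H]3[C@@H](CC[C@@]3(C)O)C(=C)C2)C1=O
F4 | step 6 | (1S,3′R,3a′S,7a′R)-3-acetyl-3′,4-dihydroxy-3′-methyl-7′-methylidene-5,5-bis(3-methylbut-2-en-1-yl)-1′,2′,3′,3a′,4′,6′,7′,7a′-octahydrospiro[cyclohex-3-ene-1,5′-indene]-2,6-dione | CC(=O)C1=C(O)C(CC=C(C)C)(CC=C(C)C)C(=O)[C@@]2(C[C@H]3[C@@H](CC[C@@]3(C)O)C(=C)C2)C1=O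
F5 | step 6 | (1S,3′R,3a′S,7′R,7a′R)-3-acetyl-3′,4-dihydroxy-3′,7′-dimethyl-5,5-bis(3-methylbut-2-en-1-yl)-7′-[(triethylsilyl)peroxy]-1′,2′,3′,3a′,4′,6′,7′,7a′-octahydrospiro[cyclohex-3-ene-1,5′-indene]-2,6-dione | CC(=O)C1=C(O)C(CC=C(C)C)(CC=C(C)C)C(=O)[C@@]2(C[C@H]3[C@@H](CC[C@@]3(C)O)[C@](C)(OO[Si](CC)(CC)CC)C2)C1=O
F6 | step 1 | (2E)-4-bromo-2-methylbut-2-en-1-ol | OC/C(C)=C/CBr
F7 | step 1 | (2E)-4-bromo-2-methylbut-2-en-1-yl methyl carbonate | COC(=O)OC/C(C)=C/CBr
F8 | step 1 | dimethyl [(5E)-7-[(methoxycarbonyl)oxy]-6-methyl-2-oxohept-5-en-1-yl]phosphonate | COP(=O)(OC)CC(=O)CC/C=C(C)/COC(=O)OC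
F9 | step 4 | 1-(2,4,6-trihydroxy-3-{[(3R,4S,5R)-5-(prop-1-en-2-yl)-1-oxaspiro[2.4]heptan-4-yl]methyl}phenyl)ethan-1-one | CC(=O)c1c(O)cc(O)c(C[C@H]2[C@@H](CC[C@]23CO3)C(C)=C)c1O
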